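**Retrosynthetic overview**

1. Target ring positions: C1 = CH–CH2OAc, C2 = C–CHO, C5=C6 = E-olefin with CH3 on C6, C8 = CH–OH, C9 = CH–side chain. The enal is taken back to a C2 vinyl triflate, and this to an (E)-cyclononenone with its ketone at C2.
2. The nine-membered ring (last ring formed) comes from Grob fragmentation of a cis-hydrindane 1,3-diol monotosylate: the C2–C6 bond, which the target does not contain, is cut and leaves C2=O and the E-C5=C6 olefin.
3. The hydrindane comes from the key aldol: a proline enamine of a chain aldehyde forms C1–C2 and closes the six-membered ring C1–C2–C6–C7–C8–C9 (first ring formed) onto one carbonyl of a purchased cyclopentane-1,3-dione (ring C2–C3–C4–C5–C6).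
4. Enabling feature: C2 is a masked ketone, C1 is alpha to the masked aldehyde of the CH2OAc carbon, and C2 lies across the nine-membered ring from the methyl-bearing olefinic C6, whose neighbour C5 can carry a nucleofuge; the ring is therefore a hydrindane minus its fusion bond.
5. The aldehyde comes from an anti-selective, catalyst-controlled allylboration of a dione acetaldehyde with an (E)-allylboronate made from (S)-citronellal (sets C8 and C9; the side-chain methyl centre is bought), then anti-Markovnikov hydration and oxidation.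

Key step: step 10

Remark: the ring-flip conformers of the (E)-cyclononene (planar chirality) are assumed to interconvert, so the four stereocentres and two olefin geometries of the formula define the target fully.
Numbering: hydrindane intermediates are numbered as octahydro-1H-indenes; C3a–C4 is the bond made in step 10 and C3a–C7a the bond cut in step 14.

**Route**

Step 1
Reactants: 1 (S)-citronellal
Product: 3 (3S)-3,7-dimethyloct-6-en-1-yne, via enol nonaflate 2 (not isolated)
Conditions: n-C4F9SO2F (1.2 equiv), phosphazene base P2-Et (2.2 equiv), DMF, −30 °C to rt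
Reagents that add atoms: none
Why: O-nonaflation of the aldehyde enolate and base-induced elimination of nonaflate in the same flask (one-pot aldehyde-to-alkyne conversion through an alkenyl nonaflate) should give the terminal alkyne with the C3 stereocentre of citronellal untouched.

Step 2
Reactants: 3 (3S)-3,7-dimethyloct-6-en-1-yne
Product: 4 (E)-alkenyl pinacolboronate, 2-[(1E,3S)-3,7-dimethylocta-1,6-dien-1-yl]-4,4,5,5-tetramethyl-1,3,2-dioxaborolane
Conditions: pinacolborane (1.1 equiv), Cp2Zr(H)Cl (5 mol%), Et3N (10 mol%), neat, 60 °C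
Reagents that add atoms: pinacolborane, [H]B1OC(C)(C)C(C)(C)O1
Why: Zirconium-catalysed syn-hydroboration of the terminal alkyne should place boron on the terminal carbon and give only the E-alkenylboronate, while the trisubstituted olefin does not react with pinacolborane.

Step 3
Reactants: 4 (E)-alkenyl pinacolboronate
Product: 6 (E)-allyl pinacolboronate 2-[(2E,4S)-4,8-dimethylnona-2,7-dien-1-yl]-4,4,5,5-tetramethyl-1,3,2-dioxaborolane, via borate complex 5 (not isolated)
Conditions: BrCH2Cl (1.5 equiv), n-BuLi (1.3 equiv), THF, −78 °C to rt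
Reagents that add atoms: bromochloromethane, ClCBr
Why: Matteson homologation: LiCH2Cl adds to boron and 1,2-migration of the alkenyl group with loss of chloride inserts one CH2 with retention of the E geometry.

Step 4
Reactants: 7 2-methylcyclopentane-1,3-dione
Product: 8 2-allyl-2-methylcyclopentane-1,3-dione
Conditions: allyl bromide (1.5 equiv), 1 M aq NaOH, rt
Reagents that add atoms: allyl bromide, C=CCBr
Why: C-alkylation of the stabilised dione enolate with a soft allylic halide in water should give the 2,2-disubstituted dione.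

Step 5
Reactants: 8 2-allyl-2-methylcyclopentane-1,3-dione
Product: 10 2-(1-methyl-2,5-dioxocyclopentyl)acetaldehyde, via ozonide 9 (not isolated)
Conditions: O3, CH2Cl2, −78 °C; then Me2S, −78 °C to rt
Reagents that add atoms: ozone, [O-][O+]=O
Why: Ozonolysis with reductive work-up cleaves the only olefin and leaves the ketones untouched.

Step 6
Reactants: 10 2-(1-methyl-2,5-dioxocyclopentyl)acetaldehyde; 6 (E)-allyl pinacolboronate
Product: 12 anti-homoallylic alcohol 2-[(2S,3S,4S)-3-ethenyl-2-hydroxy-4,8-dimethylnon-7-en-1-yl]-2-methylcyclopentane-1,3-dione, via pinacol borate ester 11 (not isolated)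
Conditions: (R)-TRIP phosphoric acid (5 mol%), 4 Å molecular sieves, toluene, −30 to 0 °C; then H2O
Reagents that add atoms: none
Why: Chiral-phosphoric-acid-catalysed allylboration through a closed chair transition state: the E geometry of 6 should set hydroxyl and side chain anti (C2/C3), the (R)-catalyst should direct attack to the Re face of the aldehyde (C2 S), C4 comes from citronellal, and the aldehyde reacts far faster than the hindered ketones.

Step 7
Reactants: 12 anti-homoallylic alcohol
Product: 13 TBS ether 2-[(2S,3S,4S)-2-(tert-butyldimethylsilyloxy)-3-ethenyl-4,8-dimethylnon-7-en-1-yl]-2-methylcyclopentane-1,3-dione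
Conditions: TBSOTf (1.2 equiv), 2,6-lutidine, CH2Cl2, −78 °C
Reagents that add atoms: tert-butyldimethylsilyl triflate, CC(C)(C)[Si](C)(C)OS(=O)(=O)C(F)(F)F
Why: Silylation of the secondary alcohol under weakly basic conditions protects the hydroxyl without enolising the dione.

Step 8
Reactants: 13 TBS ether
Product: 15 primary alcohol 2-[(2S,3S)-2-(tert-butyldimethylsilyloxy)-5-hydroxy-3-[(2S)-6-methylhept-5-en-2-yl]pentyl]-2-methylcyclopentane-1,3-dione, via alkyl catecholboronate 14 (not isolated)
Conditions: catecholborane (1.5 equiv), RhCl(PPh3)3 (3 mol%), THF, 0 °C to rt; then NaBO3·4H2O, THF/H2O, rt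
Reagents that add atoms: sodium perborate (NaBO3·4H2O), [Na+].[O-]OB=O
Why: Rhodium-catalysed anti-Markovnikov hydroboration of the monosubstituted olefin is faster than reduction of the ketones or addition to the trisubstituted olefin, and perborate oxidises the C–B bond under conditions mild enough for the dione.

Step 9
Reactants: 15 primary alcohol
Product: 16 aldehyde (3S,4S)-4-(tert-butyldimethylsilyloxy)-3-[(2S)-6-methylhept-5-en-2-yl]-5-(1-methyl-2,5-dioxocyclopentyl)pentanal
Conditions: Dess–Martin periodinane (1.2 equiv), CH2Cl2, 0 °C to rt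
Reagents that add atoms: none
Why: Neutral oxidation of the primary alcohol gives the aldehyde without epimerising C3 or touching the dione.

Step 10
Reactants: 16 aldehyde
Product: 18 cis-hydrindane ketol aldehyde (3aS,4R,5R,6S,7aS)-6-(tert-butyldimethylsilyloxy)-3a-hydroxy-7a-methyl-5-[(2S)-6-methylhept-5-en-2-yl]-1-oxooctahydro-1H-indene-4-carbaldehyde, via proline enamine 17 (not isolated)
Conditions: (R)-proline (20 mol%), DMF, rt
Reagents that add atoms: none
Why: (R)-Proline condenses only with the aldehyde to give E-enamine 17, whose alpha carbon (C4, which is C1 of the target ring) adds to one ring carbonyl (C3a, C2 of the target) through a carboxylic-acid-bridged chair transition state, and hydrolysis returns the catalyst. The closest known reactions are the Hajos–Parrish aldol of 2-alkyl-2-methylcyclopentane-1,3-diones and the proline-catalysed 6-enolexo aldolisation of dialdehydes and keto aldehydes. The six-membered ring closes in the 6-(enolexo)-exo-trig mode onto the cyclopentanedione, and only the cis ring fusion is accessible. C4, the one new centre that survives to the target, is set by the catalyst (Si face of the enamine) and reinforced by the substrate, because this face places the formyl group equatorial and trans to the equatorial C5 side chain; C3a and C7a follow from the anti (formyl/hydroxyl trans) topology of the chair and are erased in step 14. The step needs chemoselectivity, secured because the two ketones are flanked by the quaternary carbon and do not form enamines, and diastereocontrol at C4; a cis-ketol from attack on the other carbonyl would carry the same C4 configuration and should converge on ketone 23.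

Step 11
Reactants: 18 cis-hydrindane ketol aldehyde
Product: 19 triol (1S,3aS,4S,5R,6S,7aR)-6-(tert-butyldimethylsilyloxy)-4-(hydroxymethyl)-7a-methyl-5-[(2S)-6-methylhept-5-en-2-yl]octahydro-1H-indene-1,3a-diol
Conditions: NaBH4 (2 equiv), MeOH/CH2Cl2, −78 to 0 °C
Reagents that add atoms: none
Why: Borohydride reduces the aldehyde and the cyclopentanone, and hydride should approach C1 anti to the adjacent angular methyl group (as in 17-keto steroids and Hajos–Parrish ketones), so that the new C1 hydroxyl is cis to the methyl group.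

Step 12
Reactants: 19 triol
Product: 20 primary TBS ether (1S,3aS,4S,5R,6S,7aR)-6-(tert-butyldimethylsilyloxy)-4-[(tert-butyldimethylsilyloxy)methyl]-7a-methyl-5-[(2S)-6-methylhept-5-en-2-yl]octahydro-1H-indene-1,3a-diol
Conditions: TBSCl (1.05 equiv), imidazole, CH2Cl2, 0 °C
Reagents that add atoms: tert-butyldimethylsilyl chloride, CC(C)(C)[Si](C)(C)Cl
Why: The primary hydroxyl is silylated much faster than the neopentyl secondary and the tertiary hydroxyl.

Step 13
Reactants: 20 primary TBS ether
Product: 21 C1 tosylate of 20 (3a-hydroxyl free; same configuration)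
Conditions: TsCl (2 equiv), pyridine, DMAP (cat.), rt
Reagents that add atoms: 4-toluenesulfonyl chloride, Cc1ccc(cc1)S(Cl)(=O)=O
Why: Only the secondary hydroxyl is sulfonylated, because the tertiary 3a-hydroxyl is inert under these conditions and remains as the alkoxide donor for the fragmentation.

Step 14
Reactants: 21 C1 tosylate
Product: 23 (4E,7S,8R,9S)-7-(tert-butyldimethylsilyloxy)-9-[(tert-butyldimethylsilyloxy)methyl]-5-methyl-8-[(2S)-6-methylhept-5-en-2-yl]cyclonon-4-en-1-one, via potassium alkoxide 22 (not isolated)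
Conditions: KN(SiMe3)2 (1.05 equiv), THF, −78 to 0 °C
Reagents that add atoms: none
Why: Grob fragmentation of the 1,3-diol monotosylate: the C1–OTs bond is antiperiplanar to the C3a–C7a bond, so the alkoxide expels tosylate with cleavage of the ring-fusion bond, and the cis relation of tosylate and angular methyl is transferred stereospecifically into the E-olefin of the nine-membered ring; no stereocentre is formed and the base is consumed before it can enolise the new ketone.

Step 15
Reactants: 23 (E)-cyclononenone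
Product: 25 (1E,4E,7S,8R,9S)-7-(tert-butyldimethylsilyloxy)-9-[(tert-butyldimethylsilyloxy)methyl]-5-methyl-8-[(2S)-6-methylhept-5-en-2-yl]cyclonona-1,4-dien-1-yl triflate, via potassium enolate 24 (not isolated)
Conditions: KN(SiMe3)2 (1.1 equiv), THF, −78 °C; then PhNTf2, −78 to 0 °C
Reagents that add atoms: N-phenylbis(trifluoromethanesulfonimide), FC(F)(F)S(=O)(=O)N(c1ccccc1)S(=O)(=O)C(F)(F)F
Why: Kinetic deprotonation by the hindered amide should occur at the ring CH2 (C2) and not at the substituted C9, and O-triflation of the ring-cis enolate, the only geometry a nine-membered ring that already holds an E-olefin can adopt, fixes the later enal geometry.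

Step 16
Reactants: 25 dienyl triflate
Product: 26 diol (1E,4E,7S,8R,9S)-7-hydroxy-9-(hydroxymethyl)-5-methyl-8-[(2S)-6-methylhept-5-en-2-yl]cyclonona-1,4-dien-1-yl triflate
Conditions: HF·pyridine, pyridine, THF, 0 °C to rt
Reagents that add atoms: none
Why: Buffered fluoride cleaves both silyl ethers, while the vinyl triflate, both ring olefins and the stereocentres are stable to these conditions.

Step 17
Reactants: 26 diol
Product: 27 monoacetate [(1S,2E,5E,8S,9R)-8-hydroxy-6-methyl-9-[(2S)-6-methylhept-5-en-2-yl]-2-(trifluoromethylsulfonyloxy)cyclonona-2,5-dien-1-yl]methyl acetate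
Conditions: AcCl (1.05 equiv), 2,4,6-collidine, CH2Cl2, −78 °C
Reagents that add atoms: acetyl chloride, CC(Cl)=O
Why: At low temperature with a hindered base the primary hydroxyl is acylated in preference to the hindered secondary C8 hydroxyl.

Step 18
Reactants: 27 monoacetate
Product: 28 hydroxyacetyldictyolal, [(1R,2E,5E,8S,9R)-2-formyl-8-hydroxy-6-methyl-9-[(2S)-6-methylhept-5-en-2-yl]cyclonona-2,5-dien-1-yl]methyl acetate
Conditions: Pd(PPh3)4 (5 mol%), CO (1 atm), Bu3SnH (1.2 equiv, slow addition), LiCl (3 equiv), THF, 50 °C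
Reagents that add atoms: carbon monoxide, [C-]#[O+]
Why: Oxidative addition of zerovalent palladium into the vinyl triflate, CO insertion and hydride transfer from tin (palladium-catalysed reductive carbonylation of a vinyl triflate) should give the enal with retention of olefin geometry, and the homoallylic acetate and free hydroxyl are tolerated.

**Compound list**

1 | (S)-citronellal, (3S)-3,7-dimethyloct-6-enal | C[C@@H](CCC=C(C)C)CC=O | starting material
2 | (3S)-3,7-dimethylocta-1,6-dien-1-yl nonafluorobutane-1-sulfonate (E/Z mixture) | C[C@@H](CCC=C(C)C)C=COS(=O)(=O)C(F)(F)C(F)(F)C(F)(F)C(F)(F)F | intermediate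
3 | (3S)-3,7-dimethyloct-6-en-1-yne | C[C@@H](CCC=C(C)C)C#C | intermediate
4 | 2-[(1E,3S)-3,7-dimethylocta-1,6-dien-1-yl]-4,4,5,5-tetramethyl-1,3,2-dioxaborolane | CC1(C)OB(/C=C/[C@@H](C)CCC=C(C)C)OC1(C)C | intermediate
5 | lithium (chloromethyl)borate complex of 4 | [Li+].CC1(C)O[B-](CCl)(/C=C/[C@@H](C)CCC=C(C)C)OC1(C)C | intermediate
6 | 2-[(2E,4S)-4,8-dimethylnona-2,7-dien-1-yl]-4,4,5,5-tetramethyl-1,3,2-dioxaborolane | CC1(C)OB(C/C=C/[C@@H](C)CCC=C(C)C)OC1(C)C | intermediate
7 | 2-methylcyclopentane-1,3-dione | CC1C(=O)CCC1=O | starting material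
8 | 2-allyl-2-methylcyclopentane-1,3-dione | C=CCC1(C)C(=O)CCC1=O | intermediate
9 | ozonide (1,2,4-trioxolane) of 8 | CC1(CC2OOCO2)C(=O)CCC1=O | intermediate
10 | 2-(1-methyl-2,5-dioxocyclopentyl)acetaldehyde | O=CCC1(C)C(=O)CCC1=O | intermediate
11 | pinacol borate ester of alcohol 12 (O–Bpin) | C=C[C@@H]([C@@H](C)CCC=C(C)C)[C@@H](OB1OC(C)(C)C(C)(C)O1)CC2(C)C(=O)CCC2=O | intermediate
12 | 2-[(2S,3S,4S)-3-ethenyl-2-hydroxy-4,8-dimethylnon-7-en-1-yl]-2-methylcyclopentane-1,3-dione | C=C[C@@H]([C@@H](C)CCC=C(C)C)[C@@H](O)CC1(C)C(=O)CCC1=O | intermediate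
13 | 2-[(2S,3S,4S)-2-(tert-butyldimethylsilyloxy)-3-ethenyl-4,8-dimethylnon-7-en-1-yl]-2-methylcyclopentane-1,3-dione | C=C[C@@H]([C@@H](C)CCC=C(C)C)[C@@H](O[Si](C)(C)C(C)(C)C)CC1(C)C(=O)CCC1=O | intermediate
14 | primary alkyl catecholboronate from 13 (boron on the terminal carbon) | B1(CC[C@@H]([C@@H](C)CCC=C(C)C)[C@@H](O[Si](C)(C)C(C)(C)C)CC2(C)C(=O)CCC2=O)Oc3ccccc3O1 | intermediate
15 | 2-[(2S,3S)-2-(tert-butyldimethylsilyloxy)-5-hydroxy-3-[(2S)-6-methylhept-5-en-2-yl]pentyl]-2-methylcyclopentane-1,3-dione | OCC[C@@H]([C@@H](C)CCC=C(C)C)[C@@H](O[Si](C)(C)C(C)(C)C)CC1(C)C(=O)CCC1=O | intermediate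
16 | (3S,4S)-4-(tert-butyldimethylsilyloxy)-3-[(2S)-6-methylhept-5-en-2-yl]-5-(1-methyl-2,5-dioxocyclopentyl)pentanal | O=CC[C@@H]([C@@H](C)CCC=C(C)C)[C@@H](O[Si](C)(C)C(C)(C)C)CC1(C)C(=O)CCC1=O | intermediate
17 | E-enamine of aldehyde 16 with (R)-proline | OC(=O)[C@H]1CCCN1/C=C/[C@@H]([C@@H](C)CCC=C(C)C)[C@@H](O[Si](C)(C)C(C)(C)C)CC2(C)C(=O)CCC2=O | intermediate
18 | (3aS,4R,5R,6S,7aS)-6-(tert-butyldimethylsilyloxy)-3a-hydroxy-7a-methyl-5-[(2S)-6-methylhept-5-en-2-yl]-1-oxooctahydro-1H-indene-4-carbaldehyde (cis-fused; 3a-OH, 7a-CH3, 6-OTBS and the C5 side chain on one face, 4-CHO on the other) | O=C[C@@H]1[C@@H]([C@@H](C)CCC=C(C)C)[C@@H](O[Si](C)(C)C(C)(C)C)C[C@]2(C)C(=O)CC[C@]12O | intermediate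
19 | (1S,3aS,4S,5R,6S,7aR)-6-(tert-butyldimethylsilyloxy)-4-(hydroxymethyl)-7a-methyl-5-[(2S)-6-methylhept-5-en-2-yl]octahydro-1H-indene-1,3a-diol (1-OH cis to 7a-CH3) | OC[C@@H]1[C@@H]([C@@H](C)CCC=C(C)C)[C@@H](O[Si](C)(C)C(C)(C)C)C[C@]2(C)[C@@H](O)CC[C@]12O | intermediate
20 | (1S,3aS,4S,5R,6S,7aR)-6-(tert-butyldimethylsilyloxy)-4-[(tert-butyldimethylsilyloxy)methyl]-7a-methyl-5-[(2S)-6-methylhept-5-en-2-yl]octahydro-1H-indene-1,3a-diol | CC(C)(C)[Si](C)(C)OC[C@@H]1[C@@H]([C@@H](C)CCC=C(C)C)[C@@H](O[Si](C)(C)C(C)(C)C)C[C@]2(C)[C@@H](O)CC[C@]12O | intermediate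
21 | C1 4-methylbenzenesulfonate of 20 (1S,3aS,4S,5R,6S,7aR) | CC(C)(C)[Si](C)(C)OC[C@@H]1[C@@H]([C@@H](C)CCC=C(C)C)[C@@H](O[Si](C)(C)C(C)(C)C)C[C@]2(C)[C@@H](OS(=O)(=O)c3ccc(C)cc3)CC[C@]12O | intermediate
22 | potassium 3a-alkoxide of 21 | [K+].CC(C)(C)[Si](C)(C)OC[C@@H]1[C@@H]([C@@H](C)CCC=C(C)C)[C@@H](O[Si](C)(C)C(C)(C)C)C[C@]2(C)[C@@H](OS(=O)(=O)c3ccc(C)cc3)CC[C@]12[O-] | intermediate
23 | (4E,7S,8R,9S)-7-(tert-butyldimethylsilyloxy)-9-[(tert-butyldimethylsilyloxy)methyl]-5-methyl-8-[(2S)-6-methylhept-5-en-2-yl]cyclonon-4-en-1-one | CC(C)(C)[Si](C)(C)OC[C@H]1C(=O)CC/C=C(\C)C[C@H](O[Si](C)(C)C(C)(C)C)[C@@H]1[C@@H](C)CCC=C(C)C | intermediate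
24 | potassium enolate of 23 (C1–O−, C1=C2, ring-cis) | [K+].CC(C)(C)[Si](C)(C)OC[C@H]1/C([O-])=C\C/C=C(\C)C[C@H](O[Si](C)(C)C(C)(C)C)[C@@H]1[C@@H](C)CCC=C(C)C | intermediate
25 | (1E,4E,7S,8R,9S)-7-(tert-butyldimethylsilyloxy)-9-[(tert-butyldimethylsilyloxy)methyl]-5-methyl-8-[(2S)-6-methylhept-5-en-2-yl]cyclonona-1,4-dien-1-yl trifluoromethanesulfonate | CC(C)(C)[Si](C)(C)OC[C@H]1/C(OS(=O)(=O)C(F)(F)F)=C\C/C=C(\C)C[C@H](O[Si](C)(C)C(C)(C)C)[C@@H]1[C@@H](C)CCC=C(C)C | intermediate
26 | (1E,4E,7S,8R,9S)-7-hydroxy-9-(hydroxymethyl)-5-methyl-8-[(2S)-6-methylhept-5-en-2-yl]cyclonona-1,4-dien-1-yl trifluoromethanesulfonate | OC[C@H]1/C(OS(=O)(=O)C(F)(F)F)=C\C/C=C(\C)C[C@H](O)[C@@H]1[C@@H](C)CCC=C(C)C | intermediate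
27 | [(1S,2E,5E,8S,9R)-8-hydroxy-6-methyl-9-[(2S)-6-methylhept-5-en-2-yl]-2-(trifluoromethylsulfonyloxy)cyclonona-2,5-dien-1-yl]methyl acetate | CC(=O)OC[C@H]1/C(OS(=O)(=O)C(F)(F)F)=C\C/C=C(\C)C[C@H](O)[C@@H]1[C@@H](C)CCC=C(C)C | intermediate
28 | hydroxyacetyldictyolal, [(1R,2E,5E,8S,9R)-2-formyl-8-hydroxy-6-methyl-9-[(2S)-6-methylhept-5-en-2-yl]cyclonona-2,5-dien-1-yl]methyl acetate | CC(=O)OC[C@H]1/C(C=O)=C\C/C=C(\C)C[C@H](O)[C@@H]1[C@@H](C)CCC=C(C)C | target

**Step count and risks**

Total step count: 18. Longest linear sequence: 16 steps (steps 1–3 and 6–18, from (S)-citronellal).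

The three steps most likely to fail:

1. Step 10 (key aldol). The catalyst-preferred chair places the angular methyl group 1,3-diaxial to the silyloxy group at C6, so ring closure may be slow, and the reversible tertiary aldol may revert to 16, dehydrate or lose control at C4. The fallback closes the same bond as a samarium Reformatsky reaction at the ester oxidation level, without an enamine. It sets out from 16: amine-catalysed alpha-bromination (NBS, 10 mol% pyrrolidine-type catalyst, CH2Cl2, 0 °C) gives the alpha-bromo aldehyde F1 as both C2 epimers; NaClO2/NaH2PO4/2-methyl-2-butene gives the alpha-bromo acid F2; TMSCHN2 gives the alpha-bromo methyl ester F3. SmI2 (THF, −78 °C) generates the samarium enolate only at the brominated carbon, and this adds to the ring carbonyl through a chelated chair to give the hydroxy ester F4. LiAlH4 (THF, 0 °C) reduces the ester and the cyclopentanone, and the route is rejoined at triol 19.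

2. Step 11 (borohydride reduction). Hydride delivery to the cyclopentanone from the methyl-bearing face would give the C1 epimer, and its tosylate would fragment to the Z-olefin. The fallback makes the epimer on purpose and inverts it. It sets out from 18: hydroxyl-directed reduction with Me4NBH(OAc)3 (MeCN/AcOH, −20 °C), in which the tertiary 3a-hydroxyl delivers hydride to its own face, should give the 1-epi-triol F5 with the 1-hydroxyl trans to the methyl group. TBSCl/imidazole gives the primary silyl ether F6; a Mitsunobu reaction (4-nitrobenzoic acid, PPh3, DIAD, THF) inverts C1 and gives the inverted 4-nitrobenzoate F7; K2CO3/MeOH releases diol 20, where the route resumes.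

3. Step 15 (enol triflate). Deprotonation on the substituted side of the ketone (C9) would lead to beta-elimination of the silyloxy group or to epimerisation, and regiocontrol of the triflation would be lost. The fallback is a Shapiro reaction, in which the olefin position is fixed by hydrazone-directed deprotonation and the formyl carbon comes from DMF. It sets out from 23: 2,4,6-triisopropylbenzenesulfonyl hydrazide (cat. HCl, MeOH) gives the trisylhydrazone F8; n-BuLi (2.2 equiv, THF, −78 to 0 °C) gives the vinyllithium on the CH2 side, which is quenched with DMF to the bis-silyl enal F9. HF·pyridine gives the diol enal F10, and AcCl/2,4,6-collidine at −78 °C acetylates the primary hydroxyl to give target 28 directly.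

Further compounds
F1 | step 10 | 2-bromo derivative of aldehyde 16 (both C2 epimers) | O=CC(Br)[C@@H]([C@@H](C)CCC=C(C)C)[C@@H](O[Si](C)(C)C(C)(C)C)CC1(C)C(=O)CCC1=O
F2 | step 10 | 2-bromo carboxylic acid from F1 (both C2 epimers) | OC(=O)C(Br)[C@@H]([C@@H](C)CCC=C(C)C)[C@@H](O[Si](C)(C)C(C)(C)C)CC1(C)C(=O)CCC1=O
F3 | step 10 | methyl ester of F2 (both C2 epimers) | COC(=O)C(Br)[C@@H]([C@@H](C)CCC=C(C)C)[C@@H](O[Si](C)(C)C(C)(C)C)CC1(C)C(=O)CCC1=O
F4 | step 10 | methyl ester analogue of 18 (CO2CH3 in place of CHO at C4, same configuration) | COC(=O)[C@@H]1[C@@H]([C@@H](C)CCC=C(C)C)[C@@H](O[Si](C)(C)C(C)(C)C)C[C@]2(C)C(=O)CC[C@]12O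
F5 | step 11 | C1 epimer of triol 19 (1-OH trans to 7a-CH3) | OC[C@@H]1[C@@H]([C@@H](C)CCC=C(C)C)[C@@H](O[Si](C)(C)C(C)(C)C)C[C@]2(C)[C@H](O)CC[C@]12O
F6 | step 11 | C1 epimer of 20 | CC(C)(C)[Si](C)(C)OC[C@@H]1[C@@H]([C@@H](C)CCC=C(C)C)[C@@H](O[Si](C)(C)C(C)(C)C)C[C@]2(C)[C@H](O)CC[C@]12O
F7 | step 11 | C1 4-nitrobenzoate of 20 (configuration of 20) | CC(C)(C)[Si](C)(C)OC[C@@H]1[C@@H]([C@@H](C)CCC=C(C)C)[C@@H](O[Si](C)(C)C(C)(C)C)C[C@]2(C)[C@@H](OC(=O)c3ccc(cc3)[N+](=O)[O-])CC[C@]12O
F8 | step 15 | 2,4,6-triisopropylbenzenesulfonyl hydrazone of 23 | CC(C)(C)[Si](C)(C)OC[C@H]1C(=NNS(=O)(=O)c2c(cc(cc2C(C)C)C(C)C)C(C)C)CC/C=C(\C)C[C@H](O[Si](C)(C)C(C)(C)C)[C@@H]1[C@@H](C)CCC=C(C)C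
F9 | step 15 | bis-TBS ether of the deacetylated target (enal) | CC(C)(C)[Si](C)(C)OC[C@H]1/C(C=O)=C\C/C=C(\C)C[C@H](O[Si](C)(C)C(C)(C)C)[C@@H]1[C@@H](C)CCC=C(C)C
F10 | step 15 | deacetylated target (diol enal) | OC[C@H]1/C(C=O)=C\C/C=C(\C)C[C@H](O)[C@@H]1[C@@H](C)CCC=C(C)C
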